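**Strategy.** Everything rests on cutting the C2–C1′ bond between ring C and the unsubstituted ring B. C2 is the only stereocentre, an O1-bearing benzylic carbon β to the C4 carbonyl, and the C6 and C8 arms are identical, so the precursor is a flat, achiral, fully O-benzylated chromone whose C2 carries only hydrogen. A ligand-controlled rhodium-catalysed 1,4-addition of phenylboronic acid then installs ring B, converts the 4-pyranone into the dihydropyranone and sets C2 as S in one operation. The chromone is assembled from a symmetric acetophenone by twofold ortho-quinone methide benzylation, and only a neutral hydrogenolysis follows the key step.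

Key step: step 8

Remark on the chemistry: the (S)-diphosphine in step 8 is assigned from the quadrant model that holds for cyclic enones (mapped onto C2 of the chromone it predicts 2S). The sense is to be checked on chromone itself, and the (R)-ligand is used instead if the test shows the opposite. Benzyl bromide, PBr3 and DMF-DMA are treated as reagents and carry no number.

**Step 1**
Reactants: 1 2-(benzyloxy)benzaldehyde
Product: 2 [2-(benzyloxy)phenyl]methanol
Conditions: NaBH4 (0.6 equiv), MeOH, 0 °C to rt
Reagents that add atoms: none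
Why: Borohydride reduction of an aromatic aldehyde to the benzylic alcohol, with the aryl benzyl ether inert.

**Step 2**
Reactants: 2 [2-(benzyloxy)phenyl]methanol
Product: 3 2-(benzyloxy)benzyl bromide
Conditions: PBr3 (0.4 equiv), CH2Cl2, 0 °C; ice-water quench, used without chromatography
Reagents that add atoms: phosphorus tribromide, BrP(Br)Br
Why: Alcohol-to-bromide conversion with PBr3 (SN2 displacement of the phosphite ester by bromide) at low temperature, where the benzyl ether survives; the solvolysis-prone bromide is carried on directly.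

**Step 3**
Reactants: 3 2-(benzyloxy)benzyl bromide; 4 2-hydroxy-5-(4,4,5,5-tetramethyl-1,3,2-dioxaborolan-2-yl)benzaldehyde
Product: 5 5-[2-(benzyloxy)benzyl]-2-hydroxybenzaldehyde
Conditions: Pd(dppf)Cl2·CH2Cl2 (3 mol%), K2CO3 (3 equiv), THF/H2O 5:1, 60 °C, 3 added over 2 h; acidified to pH 5 on work-up
Reagents that add atoms: none
Why: sp3–sp2 Suzuki–Miyaura coupling, in which the β-hydrogen-free benzylic bromide adds to Pd(0) quickly and the para-phenoxide-activated boronate transmetalates readily, while the hydrated, aldehyde-chelated phenoxide of 4 is a poor nucleophile in wet THF and the slowly added bromide stays dilute, so C–C coupling should outpace O-benzylation.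

**Step 4**
Reactants: 5 5-[2-(benzyloxy)benzyl]-2-hydroxybenzaldehyde
Product: 6 4-[2-(benzyloxy)benzyl]-2-(hydroxymethyl)phenol
Conditions: NaBH4 (0.6 equiv), THF/MeOH, 0 °C; aq NH4Cl work-up
Reagents that add atoms: none
Why: Borohydride reduction of the salicylaldehyde to the salicyl alcohol, worked up near neutral pH so that the benzylic alcohol is not ionised prematurely.

**Step 5**
Reactants: 6 4-[2-(benzyloxy)benzyl]-2-(hydroxymethyl)phenol (2.2 equiv); 7 2',6'-dihydroxy-4'-methoxyacetophenone
Product: 10 3',5'-bis{5-[2-(benzyloxy)benzyl]-2-hydroxybenzyl}-2',6'-dihydroxy-4'-methoxyacetophenone, via ortho-quinone methide 8 (not isolated), via mono-armed acetophenone 9 (not isolated)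
Conditions: BF3·OEt2 (0.5 equiv), 1,4-dioxane, rt to 40 °C, 6 added by syringe pump over 4 h
Reagents that add atoms: none
Why: Acid-promoted dehydration of the salicyl alcohol gives ortho-quinone methide 8, which is captured in a Friedel–Crafts-type conjugate addition by C3′ and then C5′ of 7; these are the only free ring carbons of 7 and the most electron-rich carbons present, so the symmetric substrate leaves no regiochemical choice, and slow addition of 6 should suppress its self-condensation.

**Step 6**
Reactants: 10 3',5'-bis{5-[2-(benzyloxy)benzyl]-2-hydroxybenzyl}-2',6'-dihydroxy-4'-methoxyacetophenone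
Product: 11 2'-(benzyloxy)-3',5'-bis{2-(benzyloxy)-5-[2-(benzyloxy)benzyl]benzyl}-6'-hydroxy-4'-methoxyacetophenone
Conditions: BnBr (3.3 equiv), K2CO3 (4 equiv), acetone, reflux
Reagents that add atoms: benzyl bromide, BrCc1ccccc1
Why: Williamson etherification of the two arm phenols and one ring-A hydroxyl; the last ring-A hydroxyl, hydrogen-bonded to the acetyl carbonyl and flanked on both sides, should resist K2CO3/acetone, and because the two ring-A hydroxyls are equivalent either mono-etherification gives the same compound.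

**Step 7**
Reactants: 11 2'-(benzyloxy)-3',5'-bis{2-(benzyloxy)-5-[2-(benzyloxy)benzyl]benzyl}-6'-hydroxy-4'-methoxyacetophenone
Product: 13 5-(benzyloxy)-6,8-bis{2-(benzyloxy)-5-[2-(benzyloxy)benzyl]benzyl}-7-methoxy-4H-chromen-4-one, via enaminone 12 (not isolated)
Conditions: DMF-DMA (5 equiv), toluene, 100 °C; evaporate; conc. HCl (3 equiv), CH2Cl2, rt; aq NaHCO3 wash
Reagents that add atoms: N,N-dimethylformamide dimethyl acetal, COC(OC)N(C)C
Why: Enaminone chromone synthesis, in which the methyl ketone condenses with the amide acetal to the β-dimethylamino enone 12 (this supplies C2) and acid then drives addition of the chelated hydroxyl and loss of dimethylamine to close the 4-pyranone; all other phenols are already benzylated, so the acetal cannot methylate them.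

**Step 8**
Reactants: 13 5-(benzyloxy)-6,8-bis{2-(benzyloxy)-5-[2-(benzyloxy)benzyl]benzyl}-7-methoxy-4H-chromen-4-one; 14 phenylboronic acid
Product: 15 (2S)-5-(benzyloxy)-6,8-bis{2-(benzyloxy)-5-[2-(benzyloxy)benzyl]benzyl}-7-methoxy-2-phenyl-2,3-dihydro-4H-chromen-4-one
Conditions: [Rh(OH){(S)-MeO-F12-BIPHEP}]2 (3 mol%, preformed; (S)-DIFLUORPHOS as commercial stand-in), 14 (3 equiv, in portions), toluene/H2O 10:1, 30 °C
Reagents that add atoms: none
Why: Phenylboronic acid transmetalates to the chiral hydroxo-rhodium(I) complex, the phenyl-rhodium species binds the C2=C3 bond of 13 and inserts it so that phenyl ends on C2 and rhodium on C3/O as an oxa-π-allyl, and water protonates this enolate to release 15 and regenerate Rh–OH. The closest known reaction is the Hayashi–Miyaura asymmetric 1,4-addition of arylboronic acids as applied to 2-unsubstituted chromones, 5,7-dioxygenated ones included. No ring is closed; ring C only changes from a 4-pyranone to a 2,3-dihydro-4-pyranone. The C2 stereocentre is set as S by the C2-symmetric diphosphine alone, which distinguishes the two faces of the planar, stereocentre-free substrate in the insertion step. The step needs face selectivity, 1,4- over 1,2-addition and no β-aryloxide elimination to the ring-opened 2′-hydroxychalcone: the hydrogen-only C2 terminus and the flexible CH2-linked C8 arm keep the β-carbon accessible, the peri 5-benzyloxy group screens C4, every phenol is capped so nothing acidic quenches the aryl-rhodium, and the base-free aqueous medium protonates the enolate at once.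

**Step 9**
Reactants: 15 (2S)-5-(benzyloxy)-6,8-bis{2-(benzyloxy)-5-[2-(benzyloxy)benzyl]benzyl}-7-methoxy-2-phenyl-2,3-dihydro-4H-chromen-4-one
Product: 16 5''-(2''''-hydroxybenzyl)uvarinol, (2S)-5-hydroxy-6,8-bis{2-hydroxy-5-(2-hydroxybenzyl)benzyl}-7-methoxy-2-phenyl-2,3-dihydro-4H-chromen-4-one
Conditions: H2 (1 atm), 10% Pd/C, EtOAc/THF 1:1, rt, stopped at complete debenzylation
Reagents that add atoms: none
Why: Heterogeneous palladium hydrogenolysis of the five aryl benzyl ethers at room temperature, expected to be much faster than cleavage of the cyclic C2–O1 bond or reduction of the C4 ketone; with no acid or base present the ring-opening/ring-closing pathway that would racemise C2 stays closed.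

**Compound list**
1 | 2-(benzyloxy)benzaldehyde | O=Cc1ccccc1OCc1ccccc1 | starting material
2 | [2-(benzyloxy)phenyl]methanol | OCc1ccccc1OCc1ccccc1 | intermediate
3 | 2-(benzyloxy)benzyl bromide | BrCc1ccccc1OCc1ccccc1 | intermediate
4 | 2-hydroxy-5-(4,4,5,5-tetramethyl-1,3,2-dioxaborolan-2-yl)benzaldehyde | O=Cc1cc(B2OC(C)(C)C(C)(C)O2)ccc1O | starting material
5 | 5-[2-(benzyloxy)benzyl]-2-hydroxybenzaldehyde | O=Cc1cc(Cc2ccccc2OCc2ccccc2)ccc1O | intermediate
6 | 4-[2-(benzyloxy)benzyl]-2-(hydroxymethyl)phenol | OCc1cc(Cc2ccccc2OCc2ccccc2)ccc1O | intermediate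
7 | 2',6'-dihydroxy-4'-methoxyacetophenone | CC(=O)c1c(O)cc(OC)cc1O | starting material
8 | 4-[2-(benzyloxy)benzyl]-6-methylidenecyclohexa-2,4-dien-1-one (ortho-quinone methide) | C=C1C=C(Cc2ccccc2OCc2ccccc2)C=CC1=O | intermediate (not isolated)
9 | 3'-{5-[2-(benzyloxy)benzyl]-2-hydroxybenzyl}-2',6'-dihydroxy-4'-methoxyacetophenone | CC(=O)c1c(O)cc(OC)c(Cc2cc(Cc3ccccc3OCc3ccccc3)ccc2O)c1O | intermediate (not isolated)
10 | 3',5'-bis{5-[2-(benzyloxy)benzyl]-2-hydroxybenzyl}-2',6'-dihydroxy-4'-methoxyacetophenone | CC(=O)c1c(O)c(Cc2cc(Cc3ccccc3OCc3ccccc3)ccc2O)c(OC)c(Cc2cc(Cc3ccccc3OCc3ccccc3)ccc2O)c1O | intermediate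
11 | 2'-(benzyloxy)-3',5'-bis{2-(benzyloxy)-5-[2-(benzyloxy)benzyl]benzyl}-6'-hydroxy-4'-methoxyacetophenone | CC(=O)c1c(O)c(Cc2cc(Cc3ccccc3OCc3ccccc3)ccc2OCc2ccccc2)c(OC)c(Cc2cc(Cc3ccccc3OCc3ccccc3)ccc2OCc2ccccc2)c1OCc1ccccc1 | intermediate
12 | (E)-3-(dimethylamino)-1-(2-(benzyloxy)-3,5-bis{2-(benzyloxy)-5-[2-(benzyloxy)benzyl]benzyl}-6-hydroxy-4-methoxyphenyl)prop-2-en-1-one | CN(C)/C=C/C(=O)c1c(O)c(Cc2cc(Cc3ccccc3OCc3ccccc3)ccc2OCc2ccccc2)c(OC)c(Cc2cc(Cc3ccccc3OCc3ccccc3)ccc2OCc2ccccc2)c1OCc1ccccc1 | intermediate (not isolated)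
13 | 5-(benzyloxy)-6,8-bis{2-(benzyloxy)-5-[2-(benzyloxy)benzyl]benzyl}-7-methoxy-4H-chromen-4-one | COc1c(Cc2cc(Cc3ccccc3OCc3ccccc3)ccc2OCc2ccccc2)c(OCc2ccccc2)c2c(c1Cc1cc(Cc3ccccc3OCc3ccccc3)ccc1OCc1ccccc1)occc2=O | intermediate
14 | phenylboronic acid | OB(O)c1ccccc1 | starting material
15 | (2S)-5-(benzyloxy)-6,8-bis{2-(benzyloxy)-5-[2-(benzyloxy)benzyl]benzyl}-7-methoxy-2-phenyl-2,3-dihydro-4H-chromen-4-one | COc1c(Cc2cc(Cc3ccccc3OCc3ccccc3)ccc2OCc2ccccc2)c(OCc2ccccc2)c2c(c1Cc1cc(Cc3ccccc3OCc3ccccc3)ccc1OCc1ccccc1)O[C@H](c1ccccc1)CC2=O | intermediate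
16 | 5''-(2''''-hydroxybenzyl)uvarinol, (2S)-5-hydroxy-6,8-bis{2-hydroxy-5-(2-hydroxybenzyl)benzyl}-7-methoxy-2-phenyl-2,3-dihydro-4H-chromen-4-one | COc1c(Cc2cc(Cc3ccccc3O)ccc2O)c(O)c2c(c1Cc1cc(Cc3ccccc3O)ccc1O)O[C@H](c1ccccc1)CC2=O | target

**Totals**
Total step count: 9. Longest linear sequence: 9 steps (1 to 16); compounds 4, 7 and 14 enter as purchased materials.

**Steps most likely to fail**

1. Step 8. The electron-rich chromone, flanked at C5 and C8, may turn over slowly, the boronic acid may be lost by protodeboronation, or facial discrimination may be poor. The fallback sets out from 11 and comes back at 15. Claisen–Schmidt condensation of 11 with benzaldehyde (KOH, EtOH/THF, rt) should give the 2′-hydroxychalcone F1. Sodium acetate in refluxing ethanol then closes ring C by intramolecular oxa-Michael addition, favoured because the 6′-benzyloxy group twists the enone out of conjugation, to give the racemic flavanone F2. Preparative chiral-phase SFC delivers 15, and the (2R)-enantiomer F3 is re-equilibrated through F1 under the same acetate conditions and resubmitted.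

2. Step 5. The arm alcohol may self-condense under acid, the second alkylation may stall at 9, or the phenol rings of attached arms may be alkylated further. The fallback sets out from 6 (with 7) and comes back at 10. Acetylation (Ac2O, pyridine) gives the diacetate F4. Added slowly to 7 and K2CO3 in DMF at rt, F4 loses its aryl acetate to the phenoxide base, the freed phenoxide expels the benzylic acetate (base-triggered 1,4-elimination), and the quinone methide 8 is taken up at carbon by the acetophenone phenoxide. Under base only this phloroglucinol-type phenoxide is a strong carbon nucleophile. A short K2CO3/MeOH treatment strips any O-acetyl groups before isolation of 10.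

3. Step 3. The phenoxide of 4 may be O-benzylated by 3, or the phenoxide-bearing boronate may protodeboronate. The fallback sets out from 4 and comes back at 5. MOMCl and iPr2NEt in CH2Cl2 give the MOM-protected boronate F5. The same Pd(dppf)Cl2/K2CO3 coupling with 3 then gives the MOM-protected diarylmethane aldehyde F6, which now has no competing oxygen nucleophile. HCl in MeOH/THF at rt, followed by an aqueous wash to hydrolyse any dimethyl acetal, removes the MOM group and returns 5.

**Further compounds**
F1 | step 8 | (E)-1-(2-(benzyloxy)-3,5-bis{2-(benzyloxy)-5-[2-(benzyloxy)benzyl]benzyl}-6-hydroxy-4-methoxyphenyl)-3-phenylprop-2-en-1-one (2′-hydroxychalcone) | O=C(/C=C/c1ccccc1)c1c(O)c(Cc2cc(Cc3ccccc3OCc3ccccc3)ccc2OCc2ccccc2)c(OC)c(Cc2cc(Cc3ccccc3OCc3ccccc3)ccc2OCc2ccccc2)c1OCc1ccccc1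
F2 | step 8 | racemic 5-(benzyloxy)-6,8-bis{2-(benzyloxy)-5-[2-(benzyloxy)benzyl]benzyl}-7-methoxy-2-phenyl-2,3-dihydro-4H-chromen-4-one | COc1c(Cc2cc(Cc3ccccc3OCc3ccccc3)ccc2OCc2ccccc2)c(OCc2ccccc2)c2c(c1Cc1cc(Cc3ccccc3OCc3ccccc3)ccc1OCc1ccccc1)OC(c1ccccc1)CC2=O
F3 | step 8 | (2R)-5-(benzyloxy)-6,8-bis{2-(benzyloxy)-5-[2-(benzyloxy)benzyl]benzyl}-7-methoxy-2-phenyl-2,3-dihydro-4H-chromen-4-one | COc1c(Cc2cc(Cc3ccccc3OCc3ccccc3)ccc2OCc2ccccc2)c(OCc2ccccc2)c2c(c1Cc1cc(Cc3ccccc3OCc3ccccc3)ccc1OCc1ccccc1)O[C@@H](c1ccccc1)CC2=O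
F4 | step 5 | 2-(acetoxymethyl)-4-[2-(benzyloxy)benzyl]phenyl acetate | CC(=O)OCc1cc(Cc2ccccc2OCc2ccccc2)ccc1OC(C)=O
F5 | step 3 | 2-(methoxymethoxy)-5-(4,4,5,5-tetramethyl-1,3,2-dioxaborolan-2-yl)benzaldehyde | COCOc1ccc(B2OC(C)(C)C(C)(C)O2)cc1C=O
F6 | step 3 | 5-[2-(benzyloxy)benzyl]-2-(methoxymethoxy)benzaldehyde | COCOc1ccc(Cc2ccccc2OCc2ccccc2)cc1C=O
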